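The synthesis rests on cutting ring C of the upper epicatechin unit at O1–C8a and C2–C3. The key step joins an achiral 2-arylallyl MOM ether (ring A with fluorine at C8a) and 3,4-bis(benzyloxy)benzaldehyde in one flask: a reagent-controlled syn γ-alkoxyallylboration sets C2 and C3, and the C2 alkoxide then closes the pyran by SNAr at C8a. It exploits the cis C2-aryl/C3-oxygen pair of ring C and the position of C8a meta to both ring-A oxygens: O1 is kept on C2, so the syn adduct is the 2,3-cis flavan. The exocyclic C4 methylene becomes the C4 leaving group; epicatechin- and catechin-derived units are added by 4→6 and 4→8 cation couplings.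

Key step: step 5

Remark: flavan numbering (O1, C2, C3, C4, C4a, C5–C8, C8a) is used for the upper, middle and lower units; the C4 configuration of 17 and 18 is immaterial because C4 is ionised in step 10, and both are drawn as the expected major epimers.

Step 1
Reactants: 1 1,3,5-trifluorobenzene
Product: 2 1,3-bis(benzyloxy)-5-fluorobenzene
Conditions: BnOH (2.2 equiv), NaH, NMP, 0 → 90 °C
Reagents that add atoms: benzyl alcohol, OCc1ccccc1
Why: Twofold SNAr by sodium benzyloxide, each fluoride being activated inductively by the fluorines meta to it, while the third substitution should be too slow once two donor groups are in place.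

Step 2
Reactants: 2 1,3-bis(benzyloxy)-5-fluorobenzene
Product: 4 [2,4-bis(benzyloxy)-6-fluorophenyl]trimethylsilane, via aryllithium 3 (not isolated)
Conditions: n-BuLi, THF, −78 °C; then TMSCl, −78 °C → rt
Reagents that add atoms: chlorotrimethylsilane, C[Si](C)(C)Cl
Why: Directed ortho-metalation at the C–H flanked by fluorine and benzyloxy (the most acidic ring position) and silyl quench; the silyl group occupies the future C8 so that this position cannot be metalated in step 5.

Step 3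
Reactants: 5 2-bromoprop-2-en-1-ol
Product: 6 2-bromo-3-(methoxymethoxy)prop-1-ene
Conditions: MOMCl, i-Pr2NEt, CH2Cl2, 0 °C → rt
Reagents that add atoms: chloromethyl methyl ether, COCCl
Why: O-alkylation of the primary alcohol with the α-chloro ether under amine base (MOM acetal formation), to which the vinyl bromide is inert.

Step 4
Reactants: 4 [2,4-bis(benzyloxy)-6-fluorophenyl]trimethylsilane; 6 2-bromo-3-(methoxymethoxy)prop-1-ene
Product: 9 {4,6-bis(benzyloxy)-2-fluoro-3-[3-(methoxymethoxy)prop-1-en-2-yl]phenyl}trimethylsilane, via aryllithium 7 (not isolated), via arylzinc chloride 8 (not isolated)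
Conditions: n-BuLi, THF, −78 °C; ZnCl2, −78 → 0 °C; then 6, Pd2(dba)3 (2 mol %), SPhos, THF, 50 °C
Reagents that add atoms: none
Why: Second directed ortho-metalation at the only remaining C–H next to fluorine, transmetalation to zinc and Negishi coupling of the hindered arylzinc with the vinyl bromide under a zerovalent palladium/biarylphosphine catalyst; the ortho-fluoroaryllithium is kept at −78 °C until zinc is added so that no aryne forms.

Step 5
Reactants: 9 {4,6-bis(benzyloxy)-2-fluoro-3-[3-(methoxymethoxy)prop-1-en-2-yl]phenyl}trimethylsilane; 10 3,4-bis(benzyloxy)benzaldehyde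
Product: 15 (2R,3R)-5,7-bis(benzyloxy)-2-[3,4-bis(benzyloxy)phenyl]-3-(methoxymethoxy)-4-methylidene-8-(trimethylsilyl)-3,4-dihydro-2H-chromene, via allyllithium 11 (not isolated), via allylborane 12 (not isolated), via borinate 13 (not isolated), via potassium alkoxide 14 (not isolated)
Conditions: s-BuLi, THF, −78 °C; (−)-Ipc2BOMe; BF3·OEt2; 10, −78 °C; then t-BuOK, 18-crown-6, DMF, −78 → 40 °C
Reagents that add atoms: none
Why: s-BuLi removes the allylic proton next to the MOM-oxy group (the acetal oxygens hold lithium, so the alkoxy group ends up cis to the CH2 terminus), B-methoxy exchange and BF3 give allylborane 12, which adds to aldehyde 10 through a closed six-membered chair transition state and forms C2–C3, and tert-butoxide then frees the C2 alkoxide from borinate 13 so that it displaces fluoride at C8a and forms O1–C8a. The closest known reaction types are the γ-alkoxyallylboration of aldehydes with diisopinocampheylboranes (Brown allylboration) and the alkoxide SNAr closure of a pyran ring onto a 2,4-dialkoxy-6-fluorophenyl group. Ring C closes by 6-exo addition–elimination at C8a through a Meisenheimer intermediate whose charge sits on C4a, C6 and C8, away from the benzyloxy donors at C5 and C7 and next to the charge-stabilising silyl group at C8. C2 and C3 are both set in the allylboration: the cis-alkoxy geometry of 12 gives the syn adduct through the chair, and the isopinocampheyl groups derived from (+)-α-pinene should direct attack to the Si face of the aldehyde, giving (2R,3R) by analogy with the parent allyl reagent; because O1 stays on C2, syn becomes 2,3-cis. The step needs allylic rather than ring metalation, secured by the C8 silyl group on the only ring position next to fluorine, and six-ring rather than five-ring closure, secured by the MOM cap on O3; no base-labile stereocentre is present because C4 is an alkene carbon and not a ketone.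

Step 6
Reactants: 15 (2R,3R)-5,7-bis(benzyloxy)-2-[3,4-bis(benzyloxy)phenyl]-3-(methoxymethoxy)-4-methylidene-8-(trimethylsilyl)-3,4-dihydro-2H-chromene
Product: 16 (2R,3S)-5,7-bis(benzyloxy)-2-[3,4-bis(benzyloxy)phenyl]-3-(methoxymethoxy)-8-(trimethylsilyl)-2,3-dihydro-4H-chromen-4-one (2,3-cis)
Conditions: OsO4 (2 mol %), NaIO4, 2,6-lutidine, dioxane/H2O, rt
Reagents that add atoms: osmium tetroxide, O=[Os](=O)(=O)=O (direct oxygen donor, re-oxygenated by NaIO4/H2O)
Why: Lemieux–Johnson oxidative cleavage (dihydroxylation, then periodate glycol cleavage) of the 1,1-disubstituted alkene in a buffered neutral medium that should leave the base-sensitive C3 centre of the 2,3-cis ketone intact.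

Step 7
Reactants: 16 (2R,3S)-5,7-bis(benzyloxy)-2-[3,4-bis(benzyloxy)phenyl]-3-(methoxymethoxy)-8-(trimethylsilyl)-2,3-dihydro-4H-chromen-4-one
Product: 18 5,7,3',4'-tetra-O-benzyl-4β-methoxy-(−)-epicatechin, via flavan-4-ol 17 (not isolated)
Conditions: NaBH4, CeCl3·7H2O, MeOH/THF, −40 °C; then HCl in MeOH, 0 °C → rt
Reagents that add atoms: methanol, CO
Why: Luche reduction of the ketone, then in acidic methanol SN1 methanolysis of the benzylic C4 hydroxyl (capture trans to O3), transacetalisation of the MOM ether and ipso-protodesilylation at C8 (activated by the three ring-A oxygens), none of which touches C2 or C3.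

Step 8
Reactants: 19 (−)-epicatechin
Product: 20 5,7,3',4'-tetra-O-benzyl-(−)-epicatechin
Conditions: BnBr, K2CO3, DMF, 0 °C → rt
Reagents that add atoms: benzyl bromide, BrCc1ccccc1
Why: Williamson etherification of the four phenols, which are far more acidic than the secondary 3-hydroxyl, under a mild carbonate base that should avoid epimerisation at C2.

Step 9
Reactants: 20 5,7,3',4'-tetra-O-benzyl-(−)-epicatechin
Product: 21 8-bromo-5,7,3',4'-tetra-O-benzyl-(−)-epicatechin
Conditions: NBS, CH2Cl2, −78 → −20 °C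
Reagents that add atoms: N-bromosuccinimide, O=C1CCC(=O)N1Br
Why: Electrophilic aromatic bromination at C8, the more reactive free ring-A position, which leaves C6 as the only nucleophilic site for step 10 and is removed again in step 15.

Step 10
Reactants: 18 5,7,3',4'-tetra-O-benzyl-4β-methoxy-(−)-epicatechin; 21 8-bromo-5,7,3',4'-tetra-O-benzyl-(−)-epicatechin
Product: 22 5,7,3',4'-tetra-O-benzylepicatechin-(4β→6)-8-bromo-5,7,3',4'-tetra-O-benzylepicatechin
Conditions: 21 (3 equiv), TMSOTf (0.2 equiv), CH2Cl2, −78 → −30 °C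
Reagents that add atoms: none
Why: TMSOTf ionises the C4 methyl ether to a ring-A-stabilised benzylic cation (Friedel–Crafts-type flavan-4-yl coupling) that C6 of 21 captures from the face opposite the cis C2-aryl and C3-hydroxyl groups, setting the 3,4-trans (4β) centre, while the excess of 21 suppresses self-condensation of the donor.

Step 11
Reactants: 22 5,7,3',4'-tetra-O-benzylepicatechin-(4β→6)-8-bromo-5,7,3',4'-tetra-O-benzylepicatechin
Product: 23 5,7,3',4'-tetra-O-benzylepicatechin-(4β→6)-8-bromo-4β-(2-ethoxyethoxy)-5,7,3',4'-tetra-O-benzylepicatechin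
Conditions: DDQ, 2-ethoxyethanol, CH2Cl2, rt
Reagents that add atoms: 2-ethoxyethanol, CCOCCO
Why: DDQ benzylic oxidation (hydride abstraction from the C4 methylene of the middle unit, assisted by its ring-A oxygens) with capture of the cation by the alcohol trans to the C3 hydroxyl; the tertiary C4–H of the upper unit is shielded by both A rings and should not react.

Step 12
Reactants: 23 5,7,3',4'-tetra-O-benzylepicatechin-(4β→6)-8-bromo-4β-(2-ethoxyethoxy)-5,7,3',4'-tetra-O-benzylepicatechin; 24 3,4,5-tris(benzyloxy)benzoic acid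
Product: 25 3-O-[3,4,5-tris(benzyloxy)benzoyl]-5,7,3',4'-tetra-O-benzylepicatechin-(4β→6)-8-bromo-4β-(2-ethoxyethoxy)-3-O-[3,4,5-tris(benzyloxy)benzoyl]-5,7,3',4'-tetra-O-benzylepicatechin
Conditions: 24 (3 equiv), DCC, DMAP, CH2Cl2, rt
Reagents that add atoms: none
Why: Steglich esterification of the two secondary 3-hydroxyls, the only free hydroxyls present, without change at any stereocentre.

Step 13
Reactants: 26 (+)-catechin
Product: 27 5,7,3',4'-tetra-O-benzyl-(+)-catechin
Conditions: BnBr, K2CO3, DMF, 0 °C → rt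
Reagents that add atoms: benzyl bromide, BrCc1ccccc1
Why: Williamson etherification of the four phenols under carbonate base, leaving the 3-hydroxyl free as the target requires.

Step 14
Reactants: 25 bis-galloylated dimer donor; 27 5,7,3',4'-tetra-O-benzyl-(+)-catechin
Product: 28 protected trimer
Conditions: 27 (4 equiv), TMSOTf (0.3 equiv), CH2Cl2, −78 → −40 °C
Reagents that add atoms: none
Why: TMSOTf ionises the C4 ether of the middle unit (Friedel–Crafts-type flavan-4-yl coupling), the neighbouring 3-O-galloyl ester and the cis C2-aryl group shield one face, and C8 of 27, the more reactive ring-A position of catechin, should add trans to O3 to give the 4β→8 bond.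

Step 15
Reactants: 28 protected trimer
Product: 29 CNP0112921.1
Conditions: H2 (1 atm), Pd(OH)2/C, Et3N, THF/MeOH/H2O, rt
Reagents that add atoms: none
Why: Hydrogenolysis of the eighteen benzyl ethers with hydrodebromination at C8 of the middle unit (triethylamine takes up HBr), to which the gallate esters, the interflavan bonds and all stereocentres are inert.

Compound list

1 | 1,3,5-trifluorobenzene | Fc1cc(F)cc(F)c1 | starting material
2 | 1,3-bis(benzyloxy)-5-fluorobenzene | Fc1cc(OCc2ccccc2)cc(OCc2ccccc2)c1 | intermediate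
3 | [2,4-bis(benzyloxy)-6-fluorophenyl]lithium (not isolated) | [Li]c1c(F)cc(OCc2ccccc2)cc1OCc1ccccc1 | intermediate
4 | [2,4-bis(benzyloxy)-6-fluorophenyl]trimethylsilane | C[Si](C)(C)c1c(F)cc(OCc2ccccc2)cc1OCc1ccccc1 | intermediate
5 | 2-bromoprop-2-en-1-ol | C=C(Br)CO | starting material
6 | 2-bromo-3-(methoxymethoxy)prop-1-ene | C=C(Br)COCOC | intermediate
7 | [4,6-bis(benzyloxy)-2-fluoro-3-(trimethylsilyl)phenyl]lithium (not isolated) | [Li]c1c(F)c([Si](C)(C)C)c(OCc2ccccc2)cc1OCc1ccccc1 | intermediate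
8 | [4,6-bis(benzyloxy)-2-fluoro-3-(trimethylsilyl)phenyl]zinc chloride (not isolated) | Cl[Zn]c1c(F)c([Si](C)(C)C)c(OCc2ccccc2)cc1OCc1ccccc1 | intermediate
9 | {4,6-bis(benzyloxy)-2-fluoro-3-[3-(methoxymethoxy)prop-1-en-2-yl]phenyl}trimethylsilane | C=C(COCOC)c1c(F)c([Si](C)(C)C)c(OCc2ccccc2)cc1OCc1ccccc1 | intermediate
10 | 3,4-bis(benzyloxy)benzaldehyde | O=Cc1ccc(OCc2ccccc2)c(OCc2ccccc2)c1 | starting material
11 | [2-aryl-3-(methoxymethoxy)allyl]lithium, alkoxy group cis to the CH2Li terminus (not isolated) | COCO/C=C(\C[Li])c1c(F)c([Si](C)(C)C)c(OCc2ccccc2)cc1OCc1ccccc1 | intermediate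
12 | B-[2-aryl-3-(methoxymethoxy)allyl]diisopinocampheylborane, alkoxy group cis to the CH2B terminus, isopinocampheyl groups from (+)-α-pinene (not isolated) | COCO/C=C(\CB([C@@H]1C[C@@H]2C[C@H]([C@H]1C)C2(C)C)[C@@H]1C[C@@H]2C[C@H]([C@H]1C)C2(C)C)c1c(F)c([Si](C)(C)C)c(OCc2ccccc2)cc1OCc1ccccc1 | intermediate
13 | diisopinocampheylborinate of (1R,2R)-1-[3,4-bis(benzyloxy)phenyl]-3-[4,6-bis(benzyloxy)-2-fluoro-3-(trimethylsilyl)phenyl]-2-(methoxymethoxy)but-3-en-1-ol (syn; not isolated) | C=C(c1c(F)c([Si](C)(C)C)c(OCc2ccccc2)cc1OCc1ccccc1)[C@@H](OCOC)[C@H](OB([C@@H]1C[C@@H]2C[C@H]([C@H]1C)C2(C)C)[C@@H]1C[C@@H]2C[C@H]([C@H]1C)C2(C)C)c1ccc(OCc2ccccc2)c(OCc2ccccc2)c1 | intermediate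
14 | potassium (1R,2R)-alkoxide of the same syn homoallylic alcohol (not isolated) | C=C(c1c(F)c([Si](C)(C)C)c(OCc2ccccc2)cc1OCc1ccccc1)[C@@H](OCOC)[C@H]([O-])c1ccc(OCc2ccccc2)c(OCc2ccccc2)c1.[K+] | intermediate
15 | (2R,3R)-5,7-bis(benzyloxy)-2-[3,4-bis(benzyloxy)phenyl]-3-(methoxymethoxy)-4-methylidene-8-(trimethylsilyl)-3,4-dihydro-2H-chromene (2,3-cis) | c1ccccc1COc1c([Si](C)(C)C)c2c(c(OCc3ccccc3)c1)C(=C)[C@@H](OCOC)[C@@H](c1ccc(OCc3ccccc3)c(OCc3ccccc3)c1)O2 | intermediate
16 | (2R,3S)-5,7-bis(benzyloxy)-2-[3,4-bis(benzyloxy)phenyl]-3-(methoxymethoxy)-8-(trimethylsilyl)-2,3-dihydro-4H-chromen-4-one (2,3-cis) | c1ccccc1COc1c([Si](C)(C)C)c2c(c(OCc3ccccc3)c1)C(=O)[C@@H](OCOC)[C@@H](c1ccc(OCc3ccccc3)c(OCc3ccccc3)c1)O2 | intermediate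
17 | (2R,3R)-5,7-bis(benzyloxy)-2-[3,4-bis(benzyloxy)phenyl]-3-(methoxymethoxy)-8-(trimethylsilyl)chroman-4-ol, 3,4-cis epimer expected (not isolated) | c1ccccc1COc1c([Si](C)(C)C)c2c(c(OCc3ccccc3)c1)[C@@H](O)[C@@H](OCOC)[C@@H](c1ccc(OCc3ccccc3)c(OCc3ccccc3)c1)O2 | intermediate
18 | 5,7,3',4'-tetra-O-benzyl-4β-methoxy-(−)-epicatechin [(2R,3R), 2,3-cis, 3,4-trans] | c1ccccc1COc1cc2c(c(OCc3ccccc3)c1)[C@H](OC)[C@@H](O)[C@@H](c1ccc(OCc3ccccc3)c(OCc3ccccc3)c1)O2 | intermediate
19 | (−)-epicatechin | Oc1cc2c(c(O)c1)C[C@@H](O)[C@@H](c1ccc(O)c(O)c1)O2 | starting material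
20 | 5,7,3',4'-tetra-O-benzyl-(−)-epicatechin | c1ccccc1COc1cc2c(c(OCc3ccccc3)c1)C[C@@H](O)[C@@H](c1ccc(OCc3ccccc3)c(OCc3ccccc3)c1)O2 | intermediate
21 | 8-bromo-5,7,3',4'-tetra-O-benzyl-(−)-epicatechin | c1ccccc1COc1c(Br)c2c(c(OCc3ccccc3)c1)C[C@@H](O)[C@@H](c1ccc(OCc3ccccc3)c(OCc3ccccc3)c1)O2 | intermediate
22 | 5,7,3',4'-tetra-O-benzylepicatechin-(4β→6)-8-bromo-5,7,3',4'-tetra-O-benzylepicatechin (both 3-OH free) | c1ccccc1COc1cc2c(c(OCc3ccccc3)c1)[C@H](c4c(OCc3ccccc3)c(Br)c5c(c4OCc3ccccc3)C[C@@H](O)[C@@H](c4ccc(OCc3ccccc3)c(OCc3ccccc3)c4)O5)[C@@H](O)[C@@H](c1ccc(OCc3ccccc3)c(OCc3ccccc3)c1)O2 | intermediate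
23 | 5,7,3',4'-tetra-O-benzylepicatechin-(4β→6)-8-bromo-4β-(2-ethoxyethoxy)-5,7,3',4'-tetra-O-benzylepicatechin | c1ccccc1COc1cc2c(c(OCc3ccccc3)c1)[C@H](c4c(OCc3ccccc3)c(Br)c5c(c4OCc3ccccc3)[C@H](OCCOCC)[C@@H](O)[C@@H](c4ccc(OCc3ccccc3)c(OCc3ccccc3)c4)O5)[C@@H](O)[C@@H](c1ccc(OCc3ccccc3)c(OCc3ccccc3)c1)O2 | intermediate
24 | 3,4,5-tris(benzyloxy)benzoic acid | OC(=O)c1cc(OCc2ccccc2)c(OCc2ccccc2)c(OCc2ccccc2)c1 | starting material
25 | 3-O-[3,4,5-tris(benzyloxy)benzoyl]-5,7,3',4'-tetra-O-benzylepicatechin-(4β→6)-8-bromo-4β-(2-ethoxyethoxy)-3-O-[3,4,5-tris(benzyloxy)benzoyl]-5,7,3',4'-tetra-O-benzylepicatechin | c1ccccc1COc1cc2c(c(OCc3ccccc3)c1)[C@H](c4c(OCc3ccccc3)c(Br)c5c(c4OCc3ccccc3)[C@H](OCCOCC)[C@@H](OC(=O)c4cc(OCc3ccccc3)c(OCc3ccccc3)c(OCc3ccccc3)c4)[C@@H](c4ccc(OCc3ccccc3)c(OCc3ccccc3)c4)O5)[C@@H](OC(=O)c1cc(OCc3ccccc3)c(OCc3ccccc3)c(OCc3ccccc3)c1)[C@@H](c1ccc(OCc3ccccc3)c(OCc3ccccc3)c1)O2 | intermediate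
26 | (+)-catechin | Oc1cc2c(c(O)c1)C[C@H](O)[C@@H](c1ccc(O)c(O)c1)O2 | starting material
27 | 5,7,3',4'-tetra-O-benzyl-(+)-catechin | c1ccccc1COc1cc2c(c(OCc3ccccc3)c1)C[C@H](O)[C@@H](c1ccc(OCc3ccccc3)c(OCc3ccccc3)c1)O2 | intermediate
28 | protected trimer | c1ccccc1COc1cc2c(c(OCc3ccccc3)c1)[C@H](c4c(OCc3ccccc3)c(Br)c5c(c4OCc3ccccc3)[C@H](c6c(OCc3ccccc3)cc(OCc3ccccc3)c7c6O[C@H](c6ccc(OCc3ccccc3)c(OCc3ccccc3)c6)[C@@H](O)C7)[C@@H](OC(=O)c4cc(OCc3ccccc3)c(OCc3ccccc3)c(OCc3ccccc3)c4)[C@@H](c4ccc(OCc3ccccc3)c(OCc3ccccc3)c4)O5)[C@@H](OC(=O)c1cc(OCc3ccccc3)c(OCc3ccccc3)c(OCc3ccccc3)c1)[C@@H](c1ccc(OCc3ccccc3)c(OCc3ccccc3)c1)O2 | intermediate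
29 | CNP0112921.1 | O=C(O[C@@H]1[C@@H](c2c(O)cc3c(c2O)[C@H](c2c(O)cc(O)c4c2O[C@H](c2ccc(O)c(O)c2)[C@@H](O)C4)[C@@H](OC(=O)c2cc(O)c(O)c(O)c2)[C@@H](c2ccc(O)c(O)c2)O3)c2c(O)cc(O)cc2O[C@@H]1c1ccc(O)c(O)c1)c1cc(O)c(O)c(O)c1 | target

Total step count: 15.
Longest linear sequence: 11 steps (steps 1, 2, 4, 5, 6, 7, 10, 11, 12, 14, 15).

Steps most likely to fail

Step 5. Three processes may interfere. s-BuLi may add across the styrene-type double bond, or metalate the ring C–H between the two benzyloxy groups, instead of removing the allylic proton. The hindered β-aryl allylborane may react slowly. During the SNAr stage tert-butoxide may fail to free the alkoxide from boron or may move the exocyclic double bond into the ring. The fallback sets out from 9 and comes back at 15. Lithiated 9 is quenched with 2-isopropoxy-4,4,5,5-tetramethyl-1,3,2-dioxaborolane to give the isolable, configurationally stable pinacol ester of the cis-γ-(methoxymethoxy)allylboronic acid F1, whose formation can be optimised on its own. Allylboration of 10 with F1 under catalysis by the chiral phosphoric acid TRIP (the enantiomer that directs Si-face attack, (S) by analogy with the parent allylation; toluene, −30 °C) and aqueous work-up should give the syn homoallylic alcohol F2. F2 is isolated and closed in a separate operation with KH and 18-crown-6 in THF (alkoxide SNAr) to give 15.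

Step 11. Hydride abstraction may occur at the doubly benzylic C4–H of the upper unit instead of the C4 methylene of the middle unit, or the dimer may be over-oxidised. The fallback sets out from 21 and comes back at 28; it puts the C4 leaving group on the middle unit before the first coupling, in a latent form. DDQ and 2-ethoxyethanol on monomer 21 give 8-bromo-4β-(2-ethoxyethoxy)-5,7,3',4'-tetra-O-benzylepicatechin F3. Exchange with 1,3-benzothiazole-2-thiol under BF3·OEt2 gives 8-bromo-4β-(1,3-benzothiazol-2-ylsulfanyl)-5,7,3',4'-tetra-O-benzylepicatechin F4, whose C–S bond should survive TMSOTf at low temperature. Coupling of 18 with F4 under the conditions of step 10 gives the thioether dimer F5, and esterification with 24 as in step 12 gives its bis-gallate F6. Thiophilic activation of F6 with AgBF4 in the presence of 27 (THF, 0 °C) should then give 28.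

Step 10. Capture of the cation by the hindered, bromine-deactivated C6 of 21 may be slower than self-condensation of the donor through its own C8, and the methyl ether may ionise incompletely at the low temperature needed for selectivity. The fallback sets out from 18 and comes back at 22. 18 is converted with 1,3-benzothiazole-2-thiol and BF3·OEt2 into 4β-(1,3-benzothiazol-2-ylsulfanyl)-5,7,3',4'-tetra-O-benzylepicatechin F7. F7 is added slowly to AgBF4 and an excess of 21 in THF at 0 °C, so that the cation is generated under non-protic conditions at low standing concentration and should be captured at C6 to give 22.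

Further compounds
F1 | step 5 | 2-{2-[4,6-bis(benzyloxy)-2-fluoro-3-(trimethylsilyl)phenyl]-3-(methoxymethoxy)allyl}-4,4,5,5-tetramethyl-1,3,2-dioxaborolane, alkoxy group cis to the CH2B terminus | COCO/C=C(\CB1OC(C)(C)C(C)(C)O1)c1c(F)c([Si](C)(C)C)c(OCc2ccccc2)cc1OCc1ccccc1
F2 | step 5 | (1R,2R)-1-[3,4-bis(benzyloxy)phenyl]-3-[4,6-bis(benzyloxy)-2-fluoro-3-(trimethylsilyl)phenyl]-2-(methoxymethoxy)but-3-en-1-ol | C=C(c1c(F)c([Si](C)(C)C)c(OCc2ccccc2)cc1OCc1ccccc1)[C@@H](OCOC)[C@H](O)c1ccc(OCc2ccccc2)c(OCc2ccccc2)c1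
F3 | step 11 | 8-bromo-4β-(2-ethoxyethoxy)-5,7,3',4'-tetra-O-benzyl-(−)-epicatechin | c1ccccc1COc1c(Br)c2c(c(OCc3ccccc3)c1)[C@H](OCCOCC)[C@@H](O)[C@@H](c1ccc(OCc3ccccc3)c(OCc3ccccc3)c1)O2
F4 | step 11 | 8-bromo-4β-(1,3-benzothiazol-2-ylsulfanyl)-5,7,3',4'-tetra-O-benzyl-(−)-epicatechin | c1ccccc1COc1c(Br)c2c(c(OCc3ccccc3)c1)[C@H](Sc1nc3ccccc3s1)[C@@H](O)[C@@H](c1ccc(OCc3ccccc3)c(OCc3ccccc3)c1)O2
F5 | step 11 | 5,7,3',4'-tetra-O-benzylepicatechin-(4β→6)-8-bromo-4β-(1,3-benzothiazol-2-ylsulfanyl)-5,7,3',4'-tetra-O-benzylepicatechin | c1ccccc1COc1cc2c(c(OCc3ccccc3)c1)[C@H](c4c(OCc3ccccc3)c(Br)c5c(c4OCc3ccccc3)[C@H](Sc4nc6ccccc6s4)[C@@H](O)[C@@H](c4ccc(OCc3ccccc3)c(OCc3ccccc3)c4)O5)[C@@H](O)[C@@H](c1ccc(OCc3ccccc3)c(OCc3ccccc3)c1)O2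
F6 | step 11 | 3,3''-bis-O-[3,4,5-tris(benzyloxy)benzoyl] ester of F5 | c1ccccc1COc1cc2c(c(OCc3ccccc3)c1)[C@H](c4c(OCc3ccccc3)c(Br)c5c(c4OCc3ccccc3)[C@H](Sc4nc6ccccc6s4)[C@@H](OC(=O)c4cc(OCc3ccccc3)c(OCc3ccccc3)c(OCc3ccccc3)c4)[C@@H](c4ccc(OCc3ccccc3)c(OCc3ccccc3)c4)O5)[C@@H](OC(=O)c1cc(OCc3ccccc3)c(OCc3ccccc3)c(OCc3ccccc3)c1)[C@@H](c1ccc(OCc3ccccc3)c(OCc3ccccc3)c1)O2
F7 | step 10 | 4β-(1,3-benzothiazol-2-ylsulfanyl)-5,7,3',4'-tetra-O-benzyl-(−)-epicatechin | c1ccccc1COc1cc2c(c(OCc3ccccc3)c1)[C@H](Sc1nc3ccccc3s1)[C@@H](O)[C@@H](c1ccc(OCc3ccccc3)c(OCc3ccccc3)c1)O2
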